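We want to know which of ash and elm holds more target after 5.0 h at 20 °C. The two share their substrate charge, temperature and time, and differ in reagent and initiator.

common to all: substrate 10 mM

| flask | reagent | initiator | temperature | remark | time |
|---|---|---|---|---|---|
| Wednesday's | 15 mM | 96 µM | 15 °C | run made earlier |  |
| Thursday's | 15 mM | 95 µM | 26 °C | run made earlier |  |
| Friday's | 15 mM | 130 µM | 15 °C | run made earlier |  |
| Monday's | 14 mM | 78 µM | 26 °C | run made earlier |  |
| ash | 15.0 mM | 78 µM | 20 °C |  | 5.0 h |
| elm | 10.0 mM | 120 µM | 20 °C |  | 5.0 h |

- Wednesday's (time / h: target / %): 0.500: 4.7; 1.00: 10.8; 1.50: 14.2; 2.00: 17.4; 2.50: 20.8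
- Thursday's (time / h: target / %): 0.200: 6.9; 0.667: 19.4; 1.33: 31.0; 2.00: 37.0; 2.50: 40.0
- Friday's (time / h: target / %): 0.500: 7.3; 1.00: 12.0; 1.50: 17.1; 2.00: 19.8; 2.50: 23.3
- Monday's (time / h: target / %): 0.500: 14.4; 1.00: 20.8; 1.50: 27.3; 2.00: 31.5; 2.50: 33.4

(readings scatter by 1 percentage point)

* the winner by amount of target, in percent of the substrate charged; "neither" if no more than 2 percentage points parts them (ash / elm / neither)
* how much target is there at the end, in percent of the substrate charged: ash
* how much target is there at the end, in percent of the substrate charged: elm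



Two pairs of simulated runs show how those charges count. Friday's and Wednesday's runs differ in initiator, and their last readings stand at a ratio of 1.12, near the 1.16 that the square root of the initiator ratio gives, which is the usual law of a kinetic chain. Thursday's and Monday's runs look nearly the same, yet Monday's ends lower, at 33.4% of the substrate charged against 40.0%, a ratio of 1.20. The root of the initiator ratio reaches 1.10 there, but multiplied by the reagent ratio of 1.07 it reaches 1.18, a thin case, since each reading scatters by 1 percentage point.

So we carry the chain drive: one flask's reagent charge as a fraction of the other's, times the square root of its initiator charge as a fraction of the other's, at equal substrate charge, temperature and time. For elm over ash it is 0.827. Even if ash reached no further than Wednesday's last reading, that factor opens a gap of 3.6 points, wider than the margin of 2 points, so we call ash. The call hangs on the reagent: with the initiator root by itself the ratio is 1.24, so a run showing the yield unmoved by reagent would put elm ahead and overturn it.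

The forecast says ash, with 35% against 28%, a ratio of 0.800, a little under ours, and adds: “The reagent order is the main uncertainty”.

The flask gives ash, with 35.4% against 27.6%, a ratio of 0.780, a little under the drive of 0.827.

    2 substrate → homo dimer (k = 0.671 M⁻¹ h⁻¹, Ea = 65.0 kJ mol⁻¹)
    initiator → 2 initiating radical (k = 0.246 h⁻¹, Ea = 100 kJ mol⁻¹)
    2 chain carrier → ended chains (k = 3.00 × 10⁶ M⁻¹ s⁻¹, Ea = 16.0 kJ mol⁻¹)
    target ⇌ isomer of the product (K = 1.22, k = 0.252 h⁻¹, Ea = 90.0 kJ mol⁻¹, ΔH = −60.0 kJ mol⁻¹)
    reagent + chain carrier → target + initiating radical (k = 3.00 × 10⁶ M⁻¹ h⁻¹, Ea = 41.0 kJ mol⁻¹)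
    substrate + initiating radical → chain carrier (k = 5.77 × 10⁶ M⁻¹ h⁻¹, Ea = 39.0 kJ mol⁻¹)
    (constants at 20 °C)

The neighbouring flask is ash with 0.047 mM of initiator, its reagent charge, temperature and time unchanged, so its chain drive over ash is the initiator root, 0.776, which puts it at 27.5% of the substrate charged. It holds 29.0% of target at the end, more than that, with 50% of its substrate left.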